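**Retrosynthetic overview**
1. Target: (2S,3S,6R,9S,10R)-3,10-dibromo-2-chloro-α-chamigren-9-ol (chamigrane numbering: ring B = C1–C6, spiro atom C6, ring A = C6–C11). The last disconnection is the silyl ether of the C9 alcohol.
2. Key disconnection: the C6–C11 bond of the cyclohexene ring (C6, C7, C8, C9, C10, C11). This gives a monocyclic bisabolene-type precursor whose side chain ends in a vicinal bromochloride (C10–Br, C11–Cl). Forward: acid equilibration of the olefin, then bromonium-triggered cation–olefin spirocyclisation.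
3. Enabling feature: the gem-dimethyl quaternary carbon C11 lies between C10–Br and the spiro carbon C6, and the other ring-A neighbour of C6 is C7, carrying a methyl and the C7=C8 double bond. This is the signature of a Markovnikov-opened bromonium ion (C10/C11) captured by a tetrasubstituted exocyclic alkene (C6=C7) with loss of H8.
4. Precursor assembly: boron aldol (C8–C9 bond) between the ring-B methyl ketone and (S)-2-bromo-3-chloro-3-methylbutanal, then silylation and carbonyl methylenation. The ketone comes from (+)-trans-limonene oxide (Cl at C2 by diaxial epoxide opening, Br at C3 by substitution with retention, ozonolysis). The aldehyde comes from prenol by catalytic enantioselective bromochlorination.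
5. Ring order: ring B is present from the start (chiral pool); ring A is closed last, in the key step. Stereocentres: C2/C3 from limonene oxide, C10 from the catalyst, C9 from the Cornforth aldol, C6 in the key step.

Key step: step 9

Assumption: (+)-trans-limonene 1,2-oxide is used as the pure trans isomer; the C6–H configuration of the intermediates before step 9 is without consequence, because C6 becomes trigonal in step 9 (atom labels in the text follow chamigrane numbering).

Step 1
Reactants: 1 (+)-trans-limonene 1,2-oxide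
Product: 2 (1S,2S,4R)-2-chloro-1-methyl-4-(prop-1-en-2-yl)cyclohexan-1-ol
Conditions: LiCl, AcOH, THF, 0 → 23 °C
Reagents that add atoms: lithium chloride, [Li+].[Cl-]
Why: Acid-assisted halohydrin formation follows the Fürst–Plattner rule, so in the trans-oxide chloride should enter trans-diaxially at the secondary carbon with inversion, which sets the C2 chloride and leaves the tertiary alcohol at C3.

Step 2
Reactants: 2 (1S,2S,4R)-2-chloro-1-methyl-4-(prop-1-en-2-yl)cyclohexan-1-ol
Product: 3 1-[(1R,3S,4S)-3-chloro-4-hydroxy-4-methylcyclohexyl]ethan-1-one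
Conditions: O3, CH2Cl2/MeOH, −78 °C; then Me2S, −78 → 23 °C
Reagents that add atoms: ozone, [O-][O+]=O
Why: Ozonolysis with reductive work-up cleaves the only alkene to the methyl ketone and touches no stereocentre.

Step 3
Reactants: 3 1-[(1R,3S,4S)-3-chloro-4-hydroxy-4-methylcyclohexyl]ethan-1-one
Product: 4 1-[(1R,3S,4S)-4-bromo-3-chloro-4-methylcyclohexyl]ethan-1-one
Conditions: TMSBr, CH2Cl2, 0 → 23 °C
Reagents that add atoms: bromotrimethylsilane, C[Si](C)(C)Br
Why: SN1 substitution of the tertiary alcohol by bromide should pass through a cation bridged by the anti-periplanar axial chlorine, so bromide enters trans-diaxially with net retention, which is also the thermodynamically preferred tertiary bromide (methyl equatorial).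

Step 4
Reactants: 5 3-methylbut-2-en-1-ol
Product: 6 (S)-2-bromo-3-chloro-3-methylbutan-1-ol
Conditions: NBS, ClTi(Oi-Pr)3, chiral tridentate Schiff-base diol ligand (20 mol%), hexanes, −20 °C
Reagents that add atoms: N-bromosuccinimide, O=C1CCC(=O)N1Br; chlorotitanium triisopropoxide, CC(C)O[Ti](Cl)(OC(C)C)OC(C)C
Why: Titanium-mediated catalytic enantioselective bromochlorination of an allylic alcohol delivers bromine to C2 and titanium-bound chloride anti to the tertiary carbon, and the ligand enantiomer is chosen so that the S bromide (future C10) forms.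

Step 5
Reactants: 6 (S)-2-bromo-3-chloro-3-methylbutan-1-ol
Product: 7 (S)-2-bromo-3-chloro-3-methylbutanal
Conditions: Dess–Martin periodinane, CH2Cl2, 0 → 23 °C; used at once
Reagents that add atoms: none
Why: Dess–Martin oxidation works without base, so the α-bromo-β-chloro aldehyde should form without epimerisation or loss of HCl.

Step 6
Reactants: 4 1-[(1R,3S,4S)-4-bromo-3-chloro-4-methylcyclohexyl]ethan-1-one; 7 (S)-2-bromo-3-chloro-3-methylbutanal
Product: 9 (3S,4S)-4-bromo-1-[(1R,3S,4S)-4-bromo-3-chloro-4-methylcyclohexyl]-5-chloro-3-hydroxy-5-methylhexan-1-one, via dibutylboron enolate 8 (not isolated)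
Conditions: 4, Bu2BOTf, i-Pr2NEt, CH2Cl2, −78 °C; then 7, −78 °C; MeOH/pH 7 buffer
Reagents that add atoms: dibutylboron trifluoromethanesulfonate, CCCCB(CCCC)OS(=O)(=O)C(F)(F)F (its boron stays in 8 only and leaves on work-up)
Why: Kinetic boron enolisation occurs at the methyl group, and the boron aldol addition to the α-bromo aldehyde should follow the Cornforth (polar Felkin–Anh) model, attack opposite the CMe2Cl group giving the 1,2-anti bromohydrin, that is the S carbinol (future C9, cis to Br in the ring).

Step 7
Reactants: 9 (3S,4S)-4-bromo-1-[(1R,3S,4S)-4-bromo-3-chloro-4-methylcyclohexyl]-5-chloro-3-hydroxy-5-methylhexan-1-one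
Product: 10 (3S,4S)-4-bromo-1-[(1R,3S,4S)-4-bromo-3-chloro-4-methylcyclohexyl]-5-chloro-5-methyl-3-[(triisopropylsilyl)oxy]hexan-1-one
Conditions: TIPSOTf, 2,6-lutidine, CH2Cl2, −78 → 0 °C
Reagents that add atoms: triisopropylsilyl trifluoromethanesulfonate, CC(C)[Si](OS(=O)(=O)C(F)(F)F)(C(C)C)C(C)C
Why: Silyl triflate protection of the hindered secondary alcohol under weakly basic conditions gives a bulky, non-participating and acid-tolerant ether.

Step 8
Reactants: 10 (3S,4S)-4-bromo-1-[(1R,3S,4S)-4-bromo-3-chloro-4-methylcyclohexyl]-5-chloro-5-methyl-3-[(triisopropylsilyl)oxy]hexan-1-one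
Product: 11 triisopropyl({(4S,5S)-5-bromo-2-[(1R,3S,4S)-4-bromo-3-chloro-4-methylcyclohexyl]-6-chloro-6-methylhept-1-en-4-yl}oxy)silane
Conditions: Cp2TiMe2, toluene/THF, 65 °C, dark
Reagents that add atoms: dimethyltitanocene (Petasis reagent), C[Ti](C)(C1C=CC=C1)C1C=CC=C1
Why: Petasis methylenation is non-basic and should tolerate the enolisable β-silyloxy ketone and the alkyl halides, giving the 1,1-disubstituted alkene that holds all fifteen skeletal carbons.

Step 9
Reactants: 11 triisopropyl({(4S,5S)-5-bromo-2-[(1R,3S,4S)-4-bromo-3-chloro-4-methylcyclohexyl]-6-chloro-6-methylhept-1-en-4-yl}oxy)silane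
Product: 13 triisopropyl{[(3S,4R,6R,8S,9S)-4,9-dibromo-8-chloro-1,5,5,9-tetramethylspiro[5.5]undec-1-en-3-yl]oxy}silane, via tetrasubstituted E-alkene 12 (not isolated)
Conditions: TfOH (5 mol%), CH2Cl2, −20 → 0 °C; then (CF3)2CHOH added (HFIP/CH2Cl2 4:1, 0.01 M), 0 → 23 °C
Reagents that add atoms: none
Why: Proposed new method: catalytic acid should protonate the 1,1-disubstituted alkene reversibly to the tertiary C7 cation and so equilibrate the olefin isomers toward the nucleophilic tetrasubstituted alkene 12 before HFIP is added; in HFIP bromine-assisted ionisation of the tertiary C11–Cl bond then gives a configurationally defined C10/C11 bromonium ion, C6 attacks C11 anti to bromine, and the new C7 cation loses H8. The closest known reaction type is the bromonium-initiated cation–olefin (polyene) cyclisation started by solvolysis of an enantioenriched vicinal bromochloride, extended here by the in situ olefin equilibration and by a halogenated ring that carries the nucleophilic alkene. The cyclohexene ring closes in a 6-endo, chair-like mode that joins the two quaternary carbons C6 and C11. The only new stereocentre, spiro C6, should be controlled by the ring-B chair with axial C2–Cl, which shields one face of the exocyclic alkene, and for the E alkene this is reinforced by the chair transition state with C10–Br equatorial; C2, C3, C9 and C10 are carried through unchanged. The step needs ionisation of the side-chain chloride before the ring tertiary bromide (β-bromine assists far better than β-chlorine), six-ring closure through C6 and not five-ring closure through C7 (chair transition state, as in bromonium cyclisations of γ-bisabolene-type dienes), reaction through the tetrasubstituted isomer only (the other olefin isomers return through the C7 cation, and the pre-equilibration keeps the 1,1-disubstituted isomer low), and endocyclic proton loss (thermodynamically favoured under acid).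

Step 10
Reactants: 13 triisopropyl{[(3S,4R,6R,8S,9S)-4,9-dibromo-8-chloro-1,5,5,9-tetramethylspiro[5.5]undec-1-en-3-yl]oxy}silane
Product: 14 (3S,4R,6R,8S,9S)-4,9-dibromo-8-chloro-1,5,5,9-tetramethylspiro[5.5]undec-1-en-3-ol
Conditions: HF·pyridine, pyridine, THF, 0 → 23 °C
Reagents that add atoms: none
Why: Fluoride cleavage of the Si–O bond under mildly acidic conditions frees the allylic alcohol without base, so the tertiary bromide and the cis-bromohydrin should not undergo elimination.

**Compound list**
1 | (+)-trans-limonene 1,2-oxide, (1S,2R,4R)-1,2-epoxy-p-menth-8-ene | C=C(C)[C@@H]1CC[C@]2(C)O[C@@H]2C1 | starting material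
2 | (1S,2S,4R)-2-chloro-1-methyl-4-(prop-1-en-2-yl)cyclohexan-1-ol | C=C(C)[C@@H]1CC[C@](C)(O)[C@@H](Cl)C1 | intermediate
3 | 1-[(1R,3S,4S)-3-chloro-4-hydroxy-4-methylcyclohexyl]ethan-1-one | CC(=O)[C@@H]1CC[C@](C)(O)[C@@H](Cl)C1 | intermediate
4 | 1-[(1R,3S,4S)-4-bromo-3-chloro-4-methylcyclohexyl]ethan-1-one | CC(=O)[C@@H]1CC[C@](C)(Br)[C@@H](Cl)C1 | intermediate
5 | 3-methylbut-2-en-1-ol (prenol) | CC(C)=CCO | starting material
6 | (S)-2-bromo-3-chloro-3-methylbutan-1-ol | OC[C@H](Br)C(C)(C)Cl | intermediate
7 | (S)-2-bromo-3-chloro-3-methylbutanal | O=C[C@H](Br)C(C)(C)Cl | intermediate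
8 | dibutyl({1-[(1R,3S,4S)-4-bromo-3-chloro-4-methylcyclohexyl]ethenyl}oxy)borane | C=C(OB(CCCC)CCCC)[C@@H]1CC[C@](C)(Br)[C@@H](Cl)C1 | intermediate (not isolated)
9 | (3S,4S)-4-bromo-1-[(1R,3S,4S)-4-bromo-3-chloro-4-methylcyclohexyl]-5-chloro-3-hydroxy-5-methylhexan-1-one | O=C(C[C@H](O)[C@H](Br)C(C)(C)Cl)[C@@H]1CC[C@](C)(Br)[C@@H](Cl)C1 | intermediate
10 | (3S,4S)-4-bromo-1-[(1R,3S,4S)-4-bromo-3-chloro-4-methylcyclohexyl]-5-chloro-5-methyl-3-[(triisopropylsilyl)oxy]hexan-1-one | O=C(C[C@H](O[Si](C(C)C)(C(C)C)C(C)C)[C@H](Br)C(C)(C)Cl)[C@@H]1CC[C@](C)(Br)[C@@H](Cl)C1 | intermediate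
11 | triisopropyl({(4S,5S)-5-bromo-2-[(1R,3S,4S)-4-bromo-3-chloro-4-methylcyclohexyl]-6-chloro-6-methylhept-1-en-4-yl}oxy)silane | C=C(C[C@H](O[Si](C(C)C)(C(C)C)C(C)C)[C@H](Br)C(C)(C)Cl)[C@@H]1CC[C@](C)(Br)[C@@H](Cl)C1 | intermediate
12 | triisopropyl({(4S,5S)-5-bromo-2-[(3S,4S)-4-bromo-3-chloro-4-methylcyclohexylidene]-6-chloro-6-methylheptan-4-yl}oxy)silane, E isomer (C7-methyl syn to ring carbon C1) | C/C(C[C@H](O[Si](C(C)C)(C(C)C)C(C)C)[C@H](Br)C(C)(C)Cl)=C1/CC[C@](C)(Br)[C@@H](Cl)C1 | intermediate (not isolated)
13 | triisopropyl{[(3S,4R,6R,8S,9S)-4,9-dibromo-8-chloro-1,5,5,9-tetramethylspiro[5.5]undec-1-en-3-yl]oxy}silane | CC1=C[C@H](O[Si](C(C)C)(C(C)C)C(C)C)[C@H](Br)C(C)(C)[C@@]12CC[C@](C)(Br)[C@@H](Cl)C2 | intermediate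
14 | (3S,4R,6R,8S,9S)-4,9-dibromo-8-chloro-1,5,5,9-tetramethylspiro[5.5]undec-1-en-3-ol | CC1=C[C@H](O)[C@H](Br)C(C)(C)[C@@]12CC[C@](C)(Br)[C@@H](Cl)C2 | target

Total step count: 10. Longest linear sequence: 8 steps (steps 1, 2, 3, 6, 7, 8, 9, 10).

**Steps most likely to fail**

Step 9 (Proposed new method). The olefin pool may react with poor facial selectivity at C6 or through the wrong olefin isomer. Five-ring closure, fragmentation of the C7 cation, or ionisation at the ring bromide or the allylic silyl ether may also intervene. The fallback uses known chemistry and sets out from ketone 10. Thermodynamic enol triflation toward the more substituted side (Tf2O, 2,6-di-tert-butyl-4-methylpyridine, CH2Cl2) should give the tetrasubstituted enol triflate F1 together with its geometric isomer F2. Negishi methylation with retention (MeZnCl, Pd(PPh3)4, THF) should give 12 and the Z-alkene F3. Buffered solvolysis (HFIP, 2,6-di-tert-butyl-4-methylpyridine, 23 °C) is the known stereospecific bromonium-initiated cation–olefin cyclisation of a vicinal bromochloride; it should convert 12 into 13, while F3 should give mainly the C6-epimeric silyl ether F4, which is removed by chromatography. The route is rejoined at 13.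

Step 6. Aldehyde 7 may epimerise or lose HCl before the C–C bond forms, or the 1,2-induction may be low. The fallback sets out from 4. Kinetic silylation (TMSOTf, Et3N, CH2Cl2) should give the silyl enol ether F5. A Lewis-base-catalysed enantioselective Mukaiyama aldol addition (SiCl4, chiral bisphosphoramide, CH2Cl2, −78 °C) to 3-methylbut-2-enal should give the allylic alcohol F6. The hydroxyl-directed titanium/Schiff-base bromochlorination (NBS, ClTi(Oi-Pr)3), applied to this allylic alcohol, should add Br and Cl anti across the prenyl double bond under ligand control. The route is rejoined at 9.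

Step 3. Ionisation at the carbinol may proceed without stereocontrol, with elimination or with halide scrambling. The fallback sets out from 3. Anti-E2 dehydration toward C4 (POCl3, pyridine) should give the cyclohexene F7. Ionic Markovnikov hydrobromination (HBr, CH2Cl2, −78 °C), with bromide entering axially and anti to the C–Cl bond, should then install the tertiary bromide. The route is rejoined at 4.

Further compounds
F1 | step 9 | (3S,4S)-4-bromo-1-[(3S,4S)-4-bromo-3-chloro-4-methylcyclohexylidene]-5-chloro-5-methyl-3-[(triisopropylsilyl)oxy]hexyl trifluoromethanesulfonate, Z isomer (OTf syn to ring carbon C1) | FC(F)(F)S(=O)(=O)O/C(C[C@H](O[Si](C(C)C)(C(C)C)C(C)C)[C@H](Br)C(C)(C)Cl)=C1/CC[C@](C)(Br)[C@@H](Cl)C1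
F2 | step 9 | (3S,4S)-4-bromo-1-[(3S,4S)-4-bromo-3-chloro-4-methylcyclohexylidene]-5-chloro-5-methyl-3-[(triisopropylsilyl)oxy]hexyl trifluoromethanesulfonate, E isomer | FC(F)(F)S(=O)(=O)O/C(C[C@H](O[Si](C(C)C)(C(C)C)C(C)C)[C@H](Br)C(C)(C)Cl)=C1\CC[C@](C)(Br)[C@@H](Cl)C1
F3 | step 9 | Z isomer of 12, triisopropyl({(4S,5S)-5-bromo-2-[(3S,4S)-4-bromo-3-chloro-4-methylcyclohexylidene]-6-chloro-6-methylheptan-4-yl}oxy)silane | C/C(C[C@H](O[Si](C(C)C)(C(C)C)C(C)C)[C@H](Br)C(C)(C)Cl)=C1\CC[C@](C)(Br)[C@@H](Cl)C1
F4 | step 9 | triisopropyl{[(3S,4R,6S,8S,9S)-4,9-dibromo-8-chloro-1,5,5,9-tetramethylspiro[5.5]undec-1-en-3-yl]oxy}silane (C6 epimer of 13) | CC1=C[C@H](O[Si](C(C)C)(C(C)C)C(C)C)[C@H](Br)C(C)(C)[C@]12CC[C@](C)(Br)[C@@H](Cl)C2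
F5 | step 6 | ({1-[(1R,3S,4S)-4-bromo-3-chloro-4-methylcyclohexyl]ethenyl}oxy)trimethylsilane | C=C(O[Si](C)(C)C)[C@@H]1CC[C@](C)(Br)[C@@H](Cl)C1
F6 | step 6 | (S)-1-[(1R,3S,4S)-4-bromo-3-chloro-4-methylcyclohexyl]-3-hydroxy-5-methylhex-4-en-1-one | O=C(C[C@H](O)C=C(C)C)[C@@H]1CC[C@](C)(Br)[C@@H](Cl)C1
F7 | step 3 | 1-[(1R,5S)-5-chloro-4-methylcyclohex-3-en-1-yl]ethan-1-one | CC(=O)[C@@H]1CC=C(C)[C@@H](Cl)C1
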